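Ring B (C5–C6–C7–C8–C9–C10) is opened at C5–C6 and C9–C10, the two bonds that flank the C5–C10 fusion with gem-dimethyl ring A. Both form in one asymmetric intramolecular Diels–Alder reaction of an achiral triene: a 2-carboxy-4,4-dimethylcyclohexenone (ring A, dienophile C5=C10) esterified with a (Z)-dienol (C6=C7–C8=C9). The step exploits the sp2 fusion carbon C10 beside quaternary C9: a C10 carboxyl activates, tethers, fixes the C5/C9 relationship, and later leaves as CO2 to unveil C1=C10 while its oxygen is displaced from C12. The dioxane follows by SN2 peroxide closure and axial methylation of a peroxycarbenium ion.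

Key step: step 7

Atom labels: decalin carbons carry halimane numbers (C1 alkene CH, C4 CMe2, C5 fusion CH, C6/C7 ring B CH2, C8 CHMe, C9 quaternary C, C10 sp2 fusion C, C11/C12 chain CH2). Side-chain atoms are primed from the acid carbon (C1′ acid, C2′ CHMe, C3′ dioxane CH, C4′/C5′ dioxane CH2, C6′ dioxane quaternary C). β is the face of the C9 methyl.

Remark: the sense of induction in step 7 is assigned from the square-planar two-point-binding model of copper bis(oxazoline) catalysts ((S,S)-t-Bu-box = 2,2′-(propane-2,2-diyl)bis[(4S)-4-tert-butyl-4,5-dihydro-1,3-oxazole], diene on the Si face of C5); if the sense were opposite, the (R,R) ligand would give the same compound 10.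

Step 1
Reactants: 1 2,3-dimethylbuta-1,3-diene; 2 formaldehyde (charged as paraformaldehyde)
Product: 3 4,5-dimethyl-3,6-dihydro-2H-pyran
Conditions: (CH2O)n, hydroquinone (cat.), toluene, sealed tube, 180 °C
Reagents that add atoms: none
Why: Thermal hetero-Diels–Alder reaction of the 2,3-disubstituted diene with formaldehyde should give the dihydropyran, whose ring locks the two methyl-bearing alkene carbons in the cis arrangement needed later.

Step 2
Reactants: 3 4,5-dimethyl-3,6-dihydro-2H-pyran
Product: 4 3,4-dimethyl-5,6-dihydro-2H-pyran-2-one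
Conditions: [C5H5NH][CrO3Cl] (3 equiv), CH2Cl2, reflux
Reagents that add atoms: pyridinium chlorochromate, [O-][Cr](=O)(=O)Cl.c1cc[nH+]cc1
Why: Chromium-mediated allylic oxidation should attack the only CH2 that is both allylic and α to oxygen, the known conversion of 3,6-dihydro-2H-pyrans into 5,6-dihydro-2H-pyran-2-ones.

Step 3
Reactants: 4 3,4-dimethyl-5,6-dihydro-2H-pyran-2-one
Product: 5 3,4-dimethyl-5,6-dihydro-2H-pyran-2-ol (lactol)
Conditions: i-Bu2AlH (1.1 equiv), CH2Cl2, −78 °C; then MeOH, aq. potassium sodium tartrate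
Reagents that add atoms: none
Why: Half-reduction of the lactone at low temperature should stop at the lactol because the tetrahedral aluminium alkoxide does not collapse before work-up.

Step 4
Reactants: 5 3,4-dimethyl-5,6-dihydro-2H-pyran-2-ol
Product: 6 (3Z)-3,4-dimethylhexa-3,5-dien-1-ol
Conditions: Ph3PCH3Br (2.5 equiv), KOt-Bu (2.4 equiv), THF, 0 → 25 °C
Reagents that add atoms: methyltriphenylphosphonium bromide, C[P+](c1ccccc1)(c1ccccc1)c1ccccc1.[Br-]
Why: Wittig methylenation of the hydroxy enal in equilibrium with the lactol should give the dienol, the Z geometry of the tetrasubstituted alkene (CH2CH2OH cis to vinyl) being inherited from the ring.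

Step 5
Reactants: 7 4,4-dimethylcyclohex-2-en-1-one
Product: 8 2-iodo-4,4-dimethylcyclohex-2-en-1-one
Conditions: I2 (1.5 equiv), pyridine, CH2Cl2, 0 → 25 °C
Reagents that add atoms: iodine, II
Why: Amine-mediated α-iodination of the enone (conjugate addition of pyridine, iodination of the enolate, elimination) should place iodine on the α-carbon (future C10) only.

Step 6
Reactants: 8 2-iodo-4,4-dimethylcyclohex-2-en-1-one; 6 (3Z)-3,4-dimethylhexa-3,5-dien-1-ol
Product: 9 (3Z)-3,4-dimethylhexa-3,5-dien-1-yl 3,3-dimethyl-6-oxocyclohex-1-ene-1-carboxylate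
Conditions: CO (1 atm), Pd(OAc)2 (5 mol%), PPh3 (10 mol%), i-Pr2NEt, DMF, 50 °C
Reagents that add atoms: carbon monoxide, [C-]#[O+]
Why: Palladium-catalysed alkoxycarbonylation (oxidative addition of the alkenyl iodide to zerovalent palladium, CO insertion, alcoholysis of the acyl complex by the primary alcohol) should give the doubly activated enone ester, which cannot form a dienol because C4 is quaternary.

Step 7
Reactants: 9 triene ester
Product: 10 tricyclic keto lactone (5S,9R,10S)
Conditions: [Cu((S,S)-t-Bu-box)](SbF6)2 (10 mol%), 4 Å MS, CH2Cl2, −20 → 25 °C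
Reagents that add atoms: none
Why: Two-point binding of the ketone and ester carbonyls of 9 to divalent copper lowers the LUMO of the C5=C10 alkene, and the tethered diene adds across it in a concerted but asynchronous normal-demand [4+2] cycloaddition in which C5–C6 leads and C9–C10 follows. The closest known reactions are the Lewis-acid-promoted Diels–Alder additions of dienes to 2-alkoxycarbonyl-4,4-dimethylcyclohex-2-enones and the copper bis(oxazoline)-catalysed intramolecular Diels–Alder reactions of two-point-binding trienes. Ring B is closed as the six-membered [4+2] cycloadduct and the δ-lactone is closed in the same event as the tether ring of a type 1 (1,7,9-decatriene-like) intramolecular Diels–Alder reaction. Because the tether occupies the inside (Z) position of the diene terminus C9, only the cis-fused lactone can form, so the C9 arm (C11) and the C10 carboxyl end on one face, and suprafacial addition to the cis ring A alkene puts that carboxyl cis to H5; hence C5, C9 and C10 are set relative to each other by substrate geometry alone (H5 and C11 α, 9-methyl β), and the ligand, by shielding the Re face of C5, sets them absolutely. The step needs regioselectivity, which the tether fixes, and collapse of any zwitterionic intermediate to the ring instead of proton loss, which the quaternary C4 (no γ-hydrogen, no dienol) and the non-coordinating SbF6 counter-ion favour.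

Step 8
Reactants: 10 tricyclic keto lactone
Product: 11 hydroxy lactone (1R,5S,9R,10S)
Conditions: LiBH(s-Bu)3, THF, −78 °C; then H2O
Reagents that add atoms: none
Why: The bulky hydride should attack the C1 ketone from the equatorial direction, away from the syn-axial C6 methylene of ring A, giving the axial (1R) alcohol anti-periplanar to the C10–carboxyl bond, with the hindered lactone untouched at −78 °C.

Step 9
Reactants: 11 hydroxy lactone
Product: 12 C1 methanesulfonate of 11
Conditions: MsCl, Et3N, CH2Cl2, 0 °C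
Reagents that add atoms: methanesulfonyl chloride, CS(=O)(=O)Cl
Why: Sulfonylation through sulfene should convert even the hindered axial alcohol into the mesylate with retention at C1.

Step 10
Reactants: 12 mesyloxy lactone
Product: 15 iodo diene (5S,9R)-12-iodo-Δ1(10),7-bicycle, via iodo trimethylsilyl ester 13 (not isolated), via sodium iodo carboxylate 14 (not isolated)
Conditions: NaI, Me3SiCl, MeCN, 50 °C; then NaHCO3, aq. DMF, 60 °C
Reagents that add atoms: sodium iodide, [Na+].[I-]
Why: Iodotrimethylsilane made in situ should open the δ-lactone by SN2 attack of iodide at the primary C12 (the carbonyl is too hindered for acyl cleavage), and after desilylation the carboxylate should undergo anti-periplanar decarboxylative Grob-type fragmentation with loss of mesylate, which places the new alkene regiospecifically at C1=C10 and leaves C5 and C9 untouched.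

Step 11
Reactants: 16 (S)-4-benzyl-3-propanoyloxazolidin-2-one; 17 pent-4-enal
Product: 19 (S)-4-benzyl-3-[(2S,3R)-3-hydroxy-2-methylhept-6-enoyl]oxazolidin-2-one, via boron enolate 18 (not isolated)
Conditions: n-Bu2BOTf, i-Pr2NEt, CH2Cl2, −78 → 0 °C; 17, −78 → 0 °C; then pH 7 buffer, MeOH, H2O2
Reagents that add atoms: none
Why: Evans syn-aldol reaction through the Z boron enolate and a chair Zimmerman–Traxler transition state should set C2′ and C3′ (2S,3R, syn) under control of the (S)-benzyl auxiliary.

Step 12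
Reactants: 19 aldol adduct
Product: 20 (2R,3R)-2-methylhept-6-ene-1,3-diol
Conditions: LiBH4, MeOH (1 equiv), Et2O, 0 °C
Reagents that add atoms: none
Why: Borohydride reduction of the imide should release the 1,3-diol and the recoverable auxiliary without touching the stereocentres or the alkene.

Step 13
Reactants: 20 (2R,3R)-2-methylhept-6-ene-1,3-diol
Product: 21 (2R,3R)-1-(tert-butyldiphenylsilyloxy)-2-methylhept-6-en-3-ol
Conditions: t-BuPh2SiCl, imidazole, CH2Cl2, 0 °C
Reagents that add atoms: tert-butyl(chloro)diphenylsilane, CC(C)(C)[Si](Cl)(c1ccccc1)c1ccccc1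
Why: The bulky silyl chloride should react selectively at the primary hydroxyl.

Step 14
Reactants: 21 silyl ether alkenol
Product: 23 (5R)-5-[(2R)-1-(tert-butyldiphenylsilyloxy)propan-2-yl]dihydrofuran-2(3H)-one, via lactol 22 (not isolated)
Conditions: OsO4 (1 mol%), KHSO5 (as 2KHSO5·KHSO4·K2SO4, 4 equiv), DMF, 25 °C
Reagents that add atoms: potassium peroxymonosulfate, OOS(=O)(=O)[O-].[K+]
Why: Osmium-catalysed oxidative cleavage of the terminal alkene by peroxymonosulfate should give the C6′ aldehyde, which closes to lactol 22 with the free C3′ hydroxyl and is oxidised on to the γ-lactone (oxidative lactonisation of an alkenol), with C3′ untouched.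

Step 15
Reactants: 15 iodo diene; 23 γ-lactone
Product: 25 γ-hydroxy ketone (5S,9R,2′R,3′R) with both ring alkenes, via alkyllithium 24 (not isolated)
Conditions: 15, t-BuLi (2.1 equiv), Et2O–pentane, −78 °C; then 23, −78 °C; aq. NH4Cl
Reagents that add atoms: none
Why: Lithium–iodine exchange should give the primary alkyllithium, which adds once to the γ-lactone at −78 °C because the lithium hemiketal alkoxide survives until the quench, delivering the C6′ ketone and freeing the C3′ hydroxyl.

Step 16
Reactants: 25 γ-hydroxy ketone diene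
Product: 26 (6R,7R)-8-(tert-butyldiphenylsilyloxy)-6-hydroxy-7-methyl-1-[(1R,2R,4aS)-1,2,5,5-tetramethyl-1,2,3,4,4a,5,6,7-octahydronaphthalen-1-yl]octan-3-one
Conditions: H2 (1 atm), PtO2, EtOAc, 25 °C
Reagents that add atoms: none
Why: Heterogeneous hydrogenation should reduce the less shielded C7=C8 alkene from the β face, anti to the pseudo-axial C9 CH2 arm, setting C8 (R, methyl α and equatorial), while the C1=C10 alkene, buried between quaternary C9 and C5, should survive.

Step 17
Reactants: 26 hydroxy ketone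
Product: 27 C3′ methanesulfonate of 26
Conditions: MsCl, Et3N, CH2Cl2, 0 °C
Reagents that add atoms: methanesulfonyl chloride, CS(=O)(=O)Cl
Why: Mesylation of the open-chain γ-hydroxy ketone should activate C3′ with retention for the later invertive displacement.

Step 18
Reactants: 27 mesyloxy ketone
Product: 30 (3′S)-6′-methoxy-1,2-dioxane (both C6′ anomers), via dimethyl ketal 28 (not isolated), via methoxy hydroperoxide 29 (not isolated)
Conditions: HC(OMe)3, MeOH, camphorsulfonic acid (cat.), 25 °C; then H2O2 (anhydrous, in Et2O), 0 °C; then Cs2CO3, DMF, 0 → 25 °C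
Reagents that add atoms: trimethyl orthoformate, COC(OC)OC; methanol, CO; hydrogen peroxide, OO
Why: Ketalisation, exchange of one methoxy group for hydrogen peroxide to the α-methoxy hydroperoxide and base-induced 6-exo-tet intramolecular alkylation of the hydroperoxide by the mesylate (SN2, inversion at C3′ to S) should give the 1,2-dioxane as a mixture of C6′ anomers that does not matter.

Step 19
Reactants: 30 6′-methoxy-1,2-dioxane
Product: 31 (3′S,6′R)-6′-methyl-1,2-dioxane silyl ether
Conditions: Me3Al (3 equiv), Me3SiOTf (1.2 equiv), CH2Cl2, −78 °C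
Reagents that add atoms: trimethylaluminium, C[Al](C)C
Why: Proposed new method: ionisation of either anomer by Me3SiOTf should give one cyclic peroxycarbenium ion whose half-chair holds the C3′ substituent pseudo-equatorial, and methyl transfer from Me3Al along the axial trajectory should put the methyl axial and cis to the C3′ substituent (C6′ R), a stereoconvergent step whose closest known relatives are Lewis-acid-mediated substitutions of peroxyketals by allylsilanes, silyl enol ethers and Et3SiH and the axial methylation of oxocarbenium ions of cyclic ketals by Me3Al.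

Step 20
Reactants: 31 silyl ether
Product: 32 (2R)-2-[(3S,6R)-6-methyl-6-{2-[(1R,2R,4aS)-1,2,5,5-tetramethyl-1,2,3,4,4a,5,6,7-octahydronaphthalen-1-yl]ethyl}-1,2-dioxan-3-yl]propan-1-ol
Conditions: n-Bu4NF, THF, 0 °C
Reagents that add atoms: none
Why: Fluoride should cleave the silyl ether without touching the dialkyl peroxide.

Step 21
Reactants: 32 primary alcohol
Product: 33 mycaperoxide H
Conditions: TEMPO (20 mol%), PhI(OAc)2 (2.2 equiv), MeCN–pH 7 buffer (1:1), 25 °C
Reagents that add atoms: water, O
Why: Nitroxyl-catalysed oxidation with a hypervalent iodine co-oxidant in aqueous acetonitrile should take the primary alcohol through the aldehyde hydrate to the acid without epimerising C2′ and without attacking the peroxide or the hindered alkene.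

Compound list
1 | 2,3-dimethylbuta-1,3-diene | C=C(C)C(C)=C | starting material
2 | formaldehyde (charged as paraformaldehyde) | C=O | starting material
3 | 4,5-dimethyl-3,6-dihydro-2H-pyran | CC1=C(C)COCC1 | intermediate
4 | 3,4-dimethyl-5,6-dihydro-2H-pyran-2-one | CC1=C(C)C(=O)OCC1 | intermediate
5 | 3,4-dimethyl-5,6-dihydro-2H-pyran-2-ol (lactol, both anomers) | CC1=C(C)C(O)OCC1 | intermediate
6 | (3Z)-3,4-dimethylhexa-3,5-dien-1-ol | OCC/C(C)=C(C)\C=C | intermediate
7 | 4,4-dimethylcyclohex-2-en-1-one | CC1(C)CCC(=O)C=C1 | starting material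
8 | 2-iodo-4,4-dimethylcyclohex-2-en-1-one | CC1(C)CCC(=O)C(I)=C1 | intermediate
9 | (3Z)-3,4-dimethylhexa-3,5-dien-1-yl 3,3-dimethyl-6-oxocyclohex-1-ene-1-carboxylate | CC1(C)CCC(=O)C(=C1)C(=O)OCC/C(C)=C(C)\C=C | intermediate
10 | tricyclic keto lactone (5S,9R,10S): ring A 1-ketone; ring B Δ7; cis-fused δ-lactone C10–C(=O)–O–C12–C11–C9 on the α face; 9β-methyl; 5α-H | O=C1CCC(C)(C)[C@@H]2CC=C(C)[C@@]3(C)CCOC(=O)[C@@]123 | intermediate
11 | hydroxy lactone (1R,5S,9R,10S): 10 with axial C1–OH anti to the C10 acyl bond | O[C@@H]1CCC(C)(C)[C@@H]2CC=C(C)[C@@]3(C)CCOC(=O)[C@@]123 | intermediate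
12 | C1 methanesulfonate of 11 | CS(=O)(=O)O[C@@H]1CCC(C)(C)[C@@H]2CC=C(C)[C@@]3(C)CCOC(=O)[C@@]123 | intermediate
13 | trimethylsilyl ester of the ring-opened 12-iodo C10 acid (C1 mesylate kept) | CS(=O)(=O)O[C@@H]1CCC(C)(C)[C@@H]2CC=C(C)[C@@](C)(CCI)[C@]12C(=O)O[Si](C)(C)C | intermediate
14 | sodium salt of the 12-iodo C10 carboxylate (C1 mesylate kept) | CS(=O)(=O)O[C@@H]1CCC(C)(C)[C@@H]2CC=C(C)[C@@](C)(CCI)[C@]12C(=O)[O-].[Na+] | intermediate
15 | (1R,4aS)-1-(2-iodoethyl)-1,2,5,5-tetramethyl-1,4,4a,5,6,7-hexahydronaphthalene (halimane 5S,9R; Δ1(10),Δ7) | ICC[C@@]1(C)C2=CCCC(C)(C)[C@@H]2CC=C1C | intermediate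
16 | (S)-4-benzyl-3-propanoyloxazolidin-2-one | CCC(=O)N1[C@@H](Cc2ccccc2)COC1=O | starting material
17 | pent-4-enal | C=CCCC=O | starting material
18 | (Z)-di-n-butylboron enolate of 16 | C/C=C(\OB(CCCC)CCCC)N1[C@@H](Cc2ccccc2)COC1=O | intermediate
19 | (S)-4-benzyl-3-[(2S,3R)-3-hydroxy-2-methylhept-6-enoyl]oxazolidin-2-one | C=CCC[C@@H](O)[C@H](C)C(=O)N1[C@@H](Cc2ccccc2)COC1=O | intermediate
20 | (2R,3R)-2-methylhept-6-ene-1,3-diol | C=CCC[C@@H](O)[C@H](C)CO | intermediate
21 | (2R,3R)-1-(tert-butyldiphenylsilyloxy)-2-methylhept-6-en-3-ol | C=CCC[C@@H](O)[C@H](C)CO[Si](c1ccccc1)(c1ccccc1)C(C)(C)C | intermediate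
22 | (5R)-5-[(2R)-1-(tert-butyldiphenylsilyloxy)propan-2-yl]tetrahydrofuran-2-ol (lactol) | OC1CC[C@@H](O1)[C@H](C)CO[Si](c1ccccc1)(c1ccccc1)C(C)(C)C | intermediate
23 | (5R)-5-[(2R)-1-(tert-butyldiphenylsilyloxy)propan-2-yl]dihydrofuran-2(3H)-one | O=C1CC[C@@H](O1)[C@H](C)CO[Si](c1ccccc1)(c1ccccc1)C(C)(C)C | intermediate
24 | primary alkyllithium from 15 (C12–Li) | [Li]CC[C@@]1(C)C2=CCCC(C)(C)[C@@H]2CC=C1C | intermediate
25 | (6R,7R)-8-(tert-butyldiphenylsilyloxy)-6-hydroxy-7-methyl-1-[(1R,4aS)-1,2,5,5-tetramethyl-1,4,4a,5,6,7-hexahydronaphthalen-1-yl]octan-3-one | O=C(CC[C@@]1(C)C2=CCCC(C)(C)[C@@H]2CC=C1C)CC[C@@H](O)[C@H](C)CO[Si](c1ccccc1)(c1ccccc1)C(C)(C)C | intermediate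
26 | (6R,7R)-8-(tert-butyldiphenylsilyloxy)-6-hydroxy-7-methyl-1-[(1R,2R,4aS)-1,2,5,5-tetramethyl-1,2,3,4,4a,5,6,7-octahydronaphthalen-1-yl]octan-3-one | O=C(CC[C@@]1(C)C2=CCCC(C)(C)[C@@H]2CC[C@H]1C)CC[C@@H](O)[C@H](C)CO[Si](c1ccccc1)(c1ccccc1)C(C)(C)C | intermediate
27 | C3′ methanesulfonate of 26 (2′R,3′R) | O=C(CC[C@@]1(C)C2=CCCC(C)(C)[C@@H]2CC[C@H]1C)CC[C@@H](OS(C)(=O)=O)[C@H](C)CO[Si](c1ccccc1)(c1ccccc1)C(C)(C)C | intermediate
28 | C6′ dimethyl ketal of 27 | COC(OC)(CC[C@@]1(C)C2=CCCC(C)(C)[C@@H]2CC[C@H]1C)CC[C@@H](OS(C)(=O)=O)[C@H](C)CO[Si](c1ccccc1)(c1ccccc1)C(C)(C)C | intermediate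
29 | C6′ α-methoxy hydroperoxide of 27 | COC(OO)(CC[C@@]1(C)C2=CCCC(C)(C)[C@@H]2CC[C@H]1C)CC[C@@H](OS(C)(=O)=O)[C@H](C)CO[Si](c1ccccc1)(c1ccccc1)C(C)(C)C | intermediate
30 | tert-butyl{(2R)-2-[(3S)-6-methoxy-6-{2-[(1R,2R,4aS)-1,2,5,5-tetramethyl-1,2,3,4,4a,5,6,7-octahydronaphthalen-1-yl]ethyl}-1,2-dioxan-3-yl]propoxy}diphenylsilane (both C6 anomers) | C[C@H](CO[Si](c1ccccc1)(c1ccccc1)C(C)(C)C)[C@@H]1CCC(OC)(CC[C@@]2(C)C3=CCCC(C)(C)[C@@H]3CC[C@H]2C)OO1 | intermediate
31 | tert-butyl{(2R)-2-[(3S,6R)-6-methyl-6-{2-[(1R,2R,4aS)-1,2,5,5-tetramethyl-1,2,3,4,4a,5,6,7-octahydronaphthalen-1-yl]ethyl}-1,2-dioxan-3-yl]propoxy}diphenylsilane | C[C@H](CO[Si](c1ccccc1)(c1ccccc1)C(C)(C)C)[C@@H]1CC[C@@](C)(CC[C@@]2(C)C3=CCCC(C)(C)[C@@H]3CC[C@H]2C)OO1 | intermediate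
32 | (2R)-2-[(3S,6R)-6-methyl-6-{2-[(1R,2R,4aS)-1,2,5,5-tetramethyl-1,2,3,4,4a,5,6,7-octahydronaphthalen-1-yl]ethyl}-1,2-dioxan-3-yl]propan-1-ol | C[C@H](CO)[C@@H]1CC[C@@](C)(CC[C@@]2(C)C3=CCCC(C)(C)[C@@H]3CC[C@H]2C)OO1 | intermediate
33 | mycaperoxide H, (2S)-2-[(3S,6R)-6-methyl-6-{2-[(1R,2R,4aS)-1,2,5,5-tetramethyl-1,2,3,4,4a,5,6,7-octahydronaphthalen-1-yl]ethyl}-1,2-dioxan-3-yl]propanoic acid | C[C@H](C(=O)O)[C@@H]1CC[C@@](C)(CC[C@@]2(C)C3=CCCC(C)(C)[C@@H]3CC[C@H]2C)OO1 | target

Total step count: 21
Longest linear sequence: 16 steps (steps 1–4, 6–10, 15–21)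

Steps most likely to fail

Step 19. The alkylaluminium may cleave or reduce the O–O bond, or the peroxycarbenium ion may rearrange (Criegee-type oxygen insertion) faster than it accepts methyl; facial selectivity could also be lower than the axial-attack model predicts. The fallback builds the C6′ centre with the methyl already in place and sets out from 26. Wittig methylenation of the ketone (Ph3P=CH2, THF) gives the 6′-methylene alkenol F1, and mesylation gives its C3′ methanesulfonate F2. Mukaiyama–Isayama hydroperoxysilylation (Co(acac)2, O2, Et3SiH, ClCH2CH2Cl) of the 1,1-disubstituted alkene gives the tertiary triethylsilyl peroxide F3 as both C6′ epimers. K2CO3 in MeOH removes the silyl group, and the peroxide anion closes on the mesylate (SN2, inversion at C3′) to 31 and its C6′ epimer, which are separated by chromatography. The route is rejoined at 31.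

Step 7. The lactone-forming tether demands the disfavoured E conformation of the ester, so the cationic copper-bound enone may instead be attacked stepwise by the diene terminus and the resulting allyl cation may lose a proton (ene-type product), or facial discrimination may be poor.

Step 18. Ionisation of the secondary mesylate with participation of the ketal or carbonyl oxygen (tetrahydrofuran formation) and E2 elimination may outrun the 6-exo displacement by the hydroperoxide. The fallback forms the C3′–O bond first and intermolecularly, and sets out from 27. Displacement of the mesylate by the caesium salt of 2-methoxypropan-2-yl hydroperoxide (CsOH, DMF, 0 °C; SN2, inversion) gives the C3′ peroxyketal F4. Aqueous acetic acid in THF removes the ketal, and the free hydroperoxide adds to the C6′ ketone to give the cyclic peroxyhemiketal F5. F5 is ionised under the conditions of step 19 in place of 30, and the route is rejoined at 31.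

Further compounds
F1 | step 19 | (2R,3R)-1-(tert-butyldiphenylsilyloxy)-2-methyl-6-methylidene-8-[(1R,2R,4aS)-1,2,5,5-tetramethyl-1,2,3,4,4a,5,6,7-octahydronaphthalen-1-yl]octan-3-ol | C=C(CC[C@@]1(C)C2=CCCC(C)(C)[C@@H]2CC[C@H]1C)CC[C@@H](O)[C@H](C)CO[Si](c1ccccc1)(c1ccccc1)C(C)(C)C
F2 | step 19 | C3′ methanesulfonate of F1 | C=C(CC[C@@]1(C)C2=CCCC(C)(C)[C@@H]2CC[C@H]1C)CC[C@@H](OS(C)(=O)=O)[C@H](C)CO[Si](c1ccccc1)(c1ccccc1)C(C)(C)C
F3 | step 19 | C6′ tertiary triethylsilyl peroxide of F2 (both C6′ epimers) | CC[Si](CC)(CC)OOC(C)(CC[C@@]1(C)C2=CCCC(C)(C)[C@@H]2CC[C@H]1C)CC[C@@H](OS(C)(=O)=O)[C@H](C)CO[Si](c1ccccc1)(c1ccccc1)C(C)(C)C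
F4 | step 18 | (3′S)-C3′ 2-methoxypropan-2-yl peroxide of the C6′ ketone (mesylate of 27 displaced with inversion) | COC(C)(C)OO[C@@H](CCC(=O)CC[C@@]1(C)C2=CCCC(C)(C)[C@@H]2CC[C@H]1C)[C@H](C)CO[Si](c1ccccc1)(c1ccccc1)C(C)(C)C
F5 | step 18 | (3′S)-6′-hydroxy-1,2-dioxane (cyclic peroxyhemiketal, both C6′ anomers) | C[C@H](CO[Si](c1ccccc1)(c1ccccc1)C(C)(C)C)[C@@H]1CCC(O)(CC[C@@]2(C)C3=CCCC(C)(C)[C@@H]3CC[C@H]2C)OO1
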